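**Plan**

1. Labels: C1–C5 = chain B (C1 is its CH2OH), C6 = ring CH on the ether oxygen, C7 = methyl-bearing carbon on the lactone oxygen, C8/C9 = ring CH2, C10 = CHOH, C11 = fully substituted carbon, C12–C15 = chain A, C20 = lactone C=O, O21 = ether O, O22 = lactone ring O.
2. Cuts, last first: C14=C15 (Z-olefination after oxidising the end of an allyl group on C11), C10–OH back to the ketone, then C11–O21 and C11–C12 in one operation.
3. That double cut is possible because C11 carries O21, the chain carbon C12 and two carbonyl-level carbons (C10, C20). A C11 carbene between C10=O and C20=O that captures the C6 allyl ether oxygen and takes over its allyl group gives exactly this centre, and closes the dioxanone (C11–O21–C6–C7–O22–C20) and the oxepane (C11–O21–C6–C7–C8–C9–C10) at once.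
4. The seven-membered diazo keto lactone is cut at O22–C20 (acylketene capture by the C7 alcohol), C8–C9 (dioxinone dienolate on a terminal epoxide) and C6–C7 (isopropenyl Grignard on a nerol-derived aldehyde).
5. Forward: chain B aldehyde, allylic alcohol, epoxy alcohol, allyl ether, lactone ring, diazo transfer, bicyclisation (two rings and C11), then chain A is grown from the allyl group.
6. Stereochemistry: C6 and C7 from a Sharpless kinetic resolution, C11 from the cage geometry of the key step, C10 from a CBS reduction, the chain B alkene from nerol, the chain A alkene from a Still–Gennari olefination.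

Key step: step 10

Remark: step 5 is a resolution, so only the (S)-half of racemic 6 is carried forward; the target is taken as drawn, C6 (S), C7 (R), C10 (S), C11 (R).

**Route**

Step 1
Reactants: 1 nerol
Product: 2 neryl TBS ether
Conditions: TBSCl, imidazole, DMF, 0 °C to rt
Reagents that add atoms: tert-butyldimethylsilyl chloride, CC(C)(C)[Si](C)(C)Cl
Why: Imidazole-promoted silylation (O-silyl ether formation) of the primary allylic alcohol is routine and masks the C1 hydroxyl against the organometallic, Lewis-acid, oxidising and hydride reagents used later.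

Step 2
Reactants: 2 neryl TBS ether
Product: 3 racemic 6,7-epoxide of the neryl TBS ether
Conditions: mCPBA (1.05 equiv), CH2Cl2, −20 to 0 °C
Reagents that add atoms: 3-chloroperoxybenzoic acid, OOC(=O)c1cccc(Cl)c1
Why: Peracid (Prilezhaev) epoxidation takes the more electron-rich distal trisubstituted alkene because the C2=C3 alkene is deactivated by the allylic silyloxy group, and the configuration of the new epoxide carbon does not matter since that carbon is cleaved away in step 3.

Step 3
Reactants: 3 racemic 6,7-epoxide
Product: 4 (4Z)-6-silyloxy-4-methylhex-4-enal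
Conditions: H5IO6, THF/Et2O, 0 °C
Reagents that add atoms: none
Why: Periodic acid hydrolyses the trisubstituted epoxide and cleaves the resulting glycol in one pot (Malaprade-type oxidative cleavage), giving the aldehyde and acetone at a temperature and contact time that the Z-alkene and the primary silyl ether tolerate.

Step 4
Reactants: 4 silyloxy aldehyde; 5 isopropenylmagnesium bromide
Product: 6 racemic isopropenyl carbinol
Conditions: THF, −78 °C; aqueous work-up
Reagents that add atoms: none
Why: Grignard 1,2-addition of the alkenylmagnesium reagent to the unhindered aldehyde gives the 2-methyl-substituted secondary allylic alcohol that the resolution needs, and the carbinol centre is deliberately left racemic at this stage.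

Step 5
Reactants: 6 racemic isopropenyl carbinol
Product: 7 (6S,7R)-epoxy alcohol
Conditions: Ti(OiPr)4 (0.15 equiv), L-(+)-DIPT (diisopropyl (2R,3R)-tartrate, 0.2 equiv), t-BuOOH (0.45 equiv), 4 Å molecular sieves, CH2Cl2, −20 °C
Reagents that add atoms: tert-butyl hydroperoxide, CC(C)(C)OO
Why: Sharpless kinetic resolution by titanium–tartrate asymmetric epoxidation: with L-(+)-DIPT the (S)-alcohol is the fast-reacting enantiomer and takes up oxygen on the alkene face that gives the erythro (anti) epoxy alcohol, so C6 (S) and C7 (R) are fixed together by the chiral catalyst, while the (R)-alcohol stays behind and the chain B alkene, which has no free allylic hydroxyl to bind titanium, is not touched.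

Step 6
Reactants: 7 epoxy alcohol; 8 allyl bromide
Product: 9 C6 allyl ether epoxide
Conditions: NaH, Bu4NI (cat.), THF/DMF, 0 °C to rt
Reagents that add atoms: none
Why: Williamson etherification of the sodium alkoxide with allyl bromide installs the group that migrates in step 10, and in an aprotic solvent with the electrophile already present the alkoxide is alkylated faster than it can undergo Payne rearrangement, which would need attack at the fully substituted epoxide carbon.

Step 7
Reactants: 9 allyl ether epoxide; 10 2,2,6-trimethyl-4H-1,3-dioxin-4-one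
Product: 12 dioxinone tertiary alcohol, via lithium dienolate 11 (not isolated)
Conditions: 10, lithium diisopropylamide, THF, −78 °C; then 9 and BF3·OEt2, −78 °C; aqueous work-up
Reagents that add atoms: none
Why: SN2 opening of a Lewis-acid-activated terminal epoxide by the γ-carbon of a vinylogous ester enolate (the dioxinone dienolate acting as a masked acetoacetate dianion) forms C8–C9 at the unsubstituted epoxide carbon, so the C7–O bond is not broken and C7 keeps its configuration while the tertiary alcohol is set free.

Step 8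
Reactants: 12 dioxinone tertiary alcohol
Product: 14 seven-membered β-keto lactone, via acylketene 13 (not isolated)
Conditions: toluene (0.005 M), reflux
Reagents that add atoms: none
Why: Thermal retro-[4+2] fragmentation of the dioxinone releases acetone and an acylketene that is trapped intramolecularly by the C7 tertiary hydroxyl (acylketene lactonisation), with high dilution and the fully substituted C7 favouring closure of the seven-membered β-keto lactone over ketene dimerisation.

Step 9
Reactants: 14 β-keto lactone
Product: 15 seven-membered 3-diazo-2,4-dioxo lactone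
Conditions: 4-acetamidobenzenesulfonyl azide, Et3N, MeCN, 0 °C to rt
Reagents that add atoms: 4-acetamidobenzenesulfonyl azide, CC(=O)Nc1ccc(cc1)S(=O)(=O)N=[N+]=[N-]
Why: Regitz diazo transfer from the sulfonyl azide to the doubly activated C11 methylene needs only a tertiary amine base, which the lactone of the tertiary alcohol, the allyl ether and the silyl ether tolerate.

Step 10
Reactants: 15 diazo keto lactone
Product: 17 bicyclic C10 keto lactone with the allyl group on C11, via bridged oxonium ylide 16 (not isolated)
Conditions: Cu(hfacac)2 [copper bis(1,1,1,5,5,5-hexafluoropentane-2,4-dionate), divalent copper] (5 mol %), CH2Cl2, reflux, slow addition of 15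
Reagents that add atoms: none
Why: Cu(hfacac)2 takes N2 from the diazo group to give an electrophilic copper carbenoid at C11, a lone pair of the C6 allyl ether oxygen adds to it to give the bridged oxonium ylide 16, and a [2,3]-sigmatropic shift then moves the allyl group from O21 to C11 with allylic transposition, which neutralises the ylide. The closest known reaction type is the copper- or rhodium-catalysed oxonium ylide formation and [2,3]-rearrangement of allyl ethers tethered to α-diazo ketones and α-diazo β-keto esters, used here in its less common transannular, bridged form. The dioxanone ring (C11–O21–C6–C7–O22–C20) closes by six-membered attack of O21 on the carbenoid across the seven-membered lactone, and the oxepane (C11–O21–C6–C7–C8–C9–C10) is closed by the same C11–O21 bond, while C11–C12 comes from the sigmatropic step. C11 is the only new stereocentre and is fixed by the cage: O21 can reach C11 only from the lactone face on which the C6 arm of C7 lies, and the allyl group must then end up exo at the bridgehead, so C6 and C7 dictate (R)-C11. The step needs chemoselectivity for ylide formation over insertion into the ether-activated C6–H bond, cyclopropanation and carbene dimerisation; the doubly acyl-stabilised carbenoid on an electron-poor copper centre prefers the Lewis-basic oxygen, insertion into C6–H would have to build a more strained bridged γ-lactone, and slow addition at high dilution suppresses dimerisation.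

Step 11
Reactants: 17 bicyclic allyl keto lactone
Product: 19 C14 primary alcohol, via catechol alkylboronate 18 (not isolated)
Conditions: catecholborane, RhCl(PPh3)3 (2 mol %), THF, 0 °C to rt; then H2O2, pH 7 phosphate buffer, 0 °C
Reagents that add atoms: hydrogen peroxide, OO
Why: Rhodium-catalysed hydroboration with catecholborane places boron on the terminal carbon of the monosubstituted alkene (anti-Markovnikov) much faster than the uncatalysed borane attacks the hindered ketone or the trisubstituted alkene, and oxidation of the C–B bond with buffered peroxide avoids the hydroxide that could cleave the non-enolisable β-keto lactone by retro-Claisen attack.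

Step 12
Reactants: 19 C14 primary alcohol
Product: 20 C14 aldehyde
Conditions: Dess–Martin periodinane, pyridine, CH2Cl2, 0 °C to rt
Reagents that add atoms: none
Why: Dess–Martin oxidation converts the primary alcohol (drawn from its equilibrium with the hemiketal on C10) into the aldehyde under nearly neutral conditions that do not affect the silyl ether, the lactone or the fully substituted C11.

Step 13
Reactants: 20 C14 aldehyde; 21 ethyl 2-[bis(2,2,2-trifluoroethoxy)phosphoryl]propanoate
Product: 22 (Z)-enoate keto lactone
Conditions: KN(SiMe3)2, 18-crown-6, THF, −78 °C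
Reagents that add atoms: none
Why: Still–Gennari olefination, in which the electron-poor bis(trifluoroethyl) phosphonate anion with a crown-ether-separated potassium ion eliminates under kinetic control, gives the (Z)-2-methyl enoate, and at −78 °C the stabilised anion adds only to the aldehyde and not to the hindered C10 ketone or the lactone.

Step 14
Reactants: 22 (Z)-enoate keto lactone
Product: 23 (10S)-hydroxy enoate
Conditions: (R)-2-methyl-CBS-oxazaborolidine (0.3 equiv), catecholborane, toluene, −78 to −40 °C; aqueous NaHCO3 work-up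
Reagents that add atoms: none
Why: Corey–Bakshi–Shibata reduction: the (R)-oxazaborolidine coordinates the ketone oxygen on the side of the C9 methylene, away from the quaternary C11, and passes hydride from catecholborane to the carbonyl face next to the ether bridge (opposite the lactone bridge), which sets (S)-C10 under catalyst control while the enoate, the lactone and both alkenes are inert to catecholborane at low temperature.

Step 15
Reactants: 23 hydroxy enoate
Product: 24 mono-TBS triol (chain A allylic alcohol, C10–OH free)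
Conditions: iBu2AlH (3.5 equiv), CH2Cl2, −78 °C; aqueous potassium sodium tartrate
Reagents that add atoms: none
Why: 1,2-Reduction of the conjugated ethyl ester with iBu2AlH at −78 °C (ester-to-allylic-alcohol hydride reduction) leaves the alkene geometry alone, and it should outrun attack on the bridged lactone because that carbonyl is flanked by the quaternary C11 and the tertiary C7–O and lies next to the aluminium alkoxide formed at C10.

Step 16
Reactants: 24 mono-TBS triol
Product: 25 target CNP0105745.1
Conditions: HF·pyridine, pyridine, THF, 0 °C to rt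
Reagents that add atoms: none
Why: Fluoride-induced desilylation with pyridine-buffered HF·pyridine cleaves the primary allylic silyl ether under mildly acidic conditions, which avoids the basic fluoride or alkoxide media that could open the lactone or trigger retro-aldol cleavage of the C10–C11 bond.

**Compound list**

1 | nerol, (2Z)-3,7-dimethylocta-2,6-dien-1-ol | CC(C)=CCC/C(C)=C\CO | starting material
2 | tert-butyl{[(2Z)-3,7-dimethylocta-2,6-dien-1-yl]oxy}dimethylsilane | CC(C)=CCC/C(C)=C\CO[Si](C)(C)C(C)(C)C | intermediate
3 | racemic tert-butyl{[(2Z)-5-(3,3-dimethyloxiran-2-yl)-3-methylpent-2-en-1-yl]oxy}dimethylsilane | CC1(C)OC1CC/C(C)=C\CO[Si](C)(C)C(C)(C)C | intermediate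
4 | (4Z)-6-[(tert-butyldimethylsilyl)oxy]-4-methylhex-4-enal | O=CCC/C(C)=C\CO[Si](C)(C)C(C)(C)C | intermediate
5 | isopropenylmagnesium bromide | CC(=C)[Mg]Br | starting material
6 | racemic (6Z)-8-[(tert-butyldimethylsilyl)oxy]-2,6-dimethylocta-1,6-dien-3-ol | C=C(C)C(O)CC/C(C)=C\CO[Si](C)(C)C(C)(C)C | intermediate
7 | (1S,4Z)-6-[(tert-butyldimethylsilyl)oxy]-4-methyl-1-[(2R)-2-methyloxiran-2-yl]hex-4-en-1-ol | C[C@@]1(CO1)[C@@H](O)CC/C(C)=C\CO[Si](C)(C)C(C)(C)C | intermediate
8 | allyl bromide, 3-bromoprop-1-ene | C=CCBr | starting material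
9 | (2R)-2-[(1S,4Z)-6-[(tert-butyldimethylsilyl)oxy]-4-methyl-1-(prop-2-en-1-yloxy)hex-4-en-1-yl]-2-methyloxirane | C[C@@]1(CO1)[C@@H](OCC=C)CC/C(C)=C\CO[Si](C)(C)C(C)(C)C | intermediate
10 | 2,2,6-trimethyl-4H-1,3-dioxin-4-one | CC1=CC(=O)OC(C)(C)O1 | starting material
11 | lithium 2,2-dimethyl-6-methylidene-6H-1,3-dioxin-4-olate (dienolate of 10) | [Li+].C=C1C=C([O-])OC(C)(C)O1 | intermediate
12 | 6-[(3R,4S,7Z)-9-[(tert-butyldimethylsilyl)oxy]-3-hydroxy-3,7-dimethyl-4-(prop-2-en-1-yloxy)non-7-en-1-yl]-2,2-dimethyl-4H-1,3-dioxin-4-one | C=CCO[C@@H](CC/C(C)=C\CO[Si](C)(C)C(C)(C)C)[C@](C)(O)CCC1=CC(=O)OC(C)(C)O1 | intermediate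
13 | (6R,7S,10Z)-12-[(tert-butyldimethylsilyl)oxy]-6-hydroxy-6,10-dimethyl-7-(prop-2-en-1-yloxy)dodeca-1,10-diene-1,3-dione (acylketene) | C=CCO[C@@H](CC/C(C)=C\CO[Si](C)(C)C(C)(C)C)[C@](C)(O)CCC(=O)C=C=O | intermediate
14 | (7R)-7-[(1S,4Z)-6-[(tert-butyldimethylsilyl)oxy]-4-methyl-1-(prop-2-en-1-yloxy)hex-4-en-1-yl]-7-methyloxepane-2,4-dione | C=CCO[C@@H](CC/C(C)=C\CO[Si](C)(C)C(C)(C)C)[C@@]1(C)CCC(=O)CC(=O)O1 | intermediate
15 | (7R)-3-diazo-7-[(1S,4Z)-6-[(tert-butyldimethylsilyl)oxy]-4-methyl-1-(prop-2-en-1-yloxy)hex-4-en-1-yl]-7-methyloxepane-2,4-dione | C=CCO[C@@H](CC/C(C)=C\CO[Si](C)(C)C(C)(C)C)[C@@]1(C)CCC(=O)C(=[N+]=[N-])C(=O)O1 | intermediate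
16 | bridged oxonium ylide (O21 allylated and bonded to C6 and C11, C11 the carbanion centre between C10=O and C20=O) | C=CC[O+]1[C@@H](CC/C(C)=C\CO[Si](C)(C)C(C)(C)C)[C@@]2(C)CCC(=O)[C-]1C(=O)O2 | intermediate
17 | (1R,5R,9S)-9-{(3Z)-5-[(tert-butyldimethylsilyl)oxy]-3-methylpent-3-en-1-yl}-5-methyl-1-(prop-2-en-1-yl)-6,8-dioxabicyclo[3.2.2]nonane-2,7-dione | C=CC[C@@]12O[C@@H](CC/C(C)=C\CO[Si](C)(C)C(C)(C)C)[C@@](C)(CCC1=O)OC2=O | intermediate
18 | 2-{3-[(1R,5R,9S)-9-{(3Z)-5-[(tert-butyldimethylsilyl)oxy]-3-methylpent-3-en-1-yl}-5-methyl-2,7-dioxo-6,8-dioxabicyclo[3.2.2]nonan-1-yl]propyl}-1,3,2-benzodioxaborole | c1ccc2OB(CCC[C@@]34O[C@@H](CC/C(C)=C\CO[Si](C)(C)C(C)(C)C)[C@@](C)(CCC3=O)OC4=O)Oc2c1 | intermediate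
19 | (1R,5R,9S)-9-{(3Z)-5-[(tert-butyldimethylsilyl)oxy]-3-methylpent-3-en-1-yl}-1-(3-hydroxypropyl)-5-methyl-6,8-dioxabicyclo[3.2.2]nonane-2,7-dione | OCCC[C@@]12O[C@@H](CC/C(C)=C\CO[Si](C)(C)C(C)(C)C)[C@@](C)(CCC1=O)OC2=O | intermediate
20 | 3-[(1R,5R,9S)-9-{(3Z)-5-[(tert-butyldimethylsilyl)oxy]-3-methylpent-3-en-1-yl}-5-methyl-2,7-dioxo-6,8-dioxabicyclo[3.2.2]nonan-1-yl]propanal | O=CCC[C@@]12O[C@@H](CC/C(C)=C\CO[Si](C)(C)C(C)(C)C)[C@@](C)(CCC1=O)OC2=O | intermediate
21 | ethyl 2-[bis(2,2,2-trifluoroethoxy)phosphoryl]propanoate | CCOC(=O)C(C)P(=O)(OCC(F)(F)F)OCC(F)(F)F | starting material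
22 | ethyl (2Z)-5-[(1R,5R,9S)-9-{(3Z)-5-[(tert-butyldimethylsilyl)oxy]-3-methylpent-3-en-1-yl}-5-methyl-2,7-dioxo-6,8-dioxabicyclo[3.2.2]nonan-1-yl]-2-methylpent-2-enoate | CCOC(=O)/C(C)=C\CC[C@@]12O[C@@H](CC/C(C)=C\CO[Si](C)(C)C(C)(C)C)[C@@](C)(CCC1=O)OC2=O | intermediate
23 | ethyl (2Z)-5-[(1R,2S,5R,9S)-9-{(3Z)-5-[(tert-butyldimethylsilyl)oxy]-3-methylpent-3-en-1-yl}-2-hydroxy-5-methyl-7-oxo-6,8-dioxabicyclo[3.2.2]nonan-1-yl]-2-methylpent-2-enoate | CCOC(=O)/C(C)=C\CC[C@@]12O[C@@H](CC/C(C)=C\CO[Si](C)(C)C(C)(C)C)[C@@](C)(CC[C@@H]1O)OC2=O | intermediate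
24 | (1R,2S,5R,9S)-9-{(3Z)-5-[(tert-butyldimethylsilyl)oxy]-3-methylpent-3-en-1-yl}-2-hydroxy-1-[(3Z)-5-hydroxy-4-methylpent-3-en-1-yl]-5-methyl-6,8-dioxabicyclo[3.2.2]nonan-7-one | C/C(=C/CC[C@@]12O[C@@H](CC/C(C)=C\CO[Si](C)(C)C(C)(C)C)[C@@](C)(CC[C@@H]1O)OC2=O)CO | intermediate
25 | (1R,2S,5R,9S)-2-hydroxy-9-[(3Z)-5-hydroxy-3-methylpent-3-en-1-yl]-1-[(3Z)-5-hydroxy-4-methylpent-3-en-1-yl]-5-methyl-6,8-dioxabicyclo[3.2.2]nonan-7-one (CNP0105745.1) | C/C(=C/CC[C@@]12O[C@@H](CC/C(C)=C\CO)[C@@](C)(CC[C@@H]1O)OC2=O)CO | target

**Step count and risks**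

Total: 16 steps. Longest linear sequence: 16 steps, from nerol (1) to 25; all other building blocks are commercial.

The three steps most likely to fail:

Step 10 (key step). The ether oxygen has to reach the carbenoid across the seven-membered lactone. If that folding is slow, the carbenoid is consumed by insertion into the ether-activated C6–H bond, by transfer of the allyl group to a carbonyl oxygen, or by dimerisation. The fallback sets out from 9 and returns at 17. It makes the dioxanone first by the same kind of carbenoid capture and [2,3] allyl shift in an unbridged, monocyclic setting, and closes the three-carbon bridge afterwards.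
- LiCH2CN (from MeCN and n-BuLi, THF, −78 °C) opens epoxide 9 at C8 to give the hydroxy nitrile F1.
- Bromoacetyl bromide and pyridine give the bromoacetate F2, and N,N'-ditosylhydrazine with DBU converts it into the diazoacetate F3.
- Cu(acac)2 in refluxing CH2Cl2 then forms C11–O21 and C11–C12, giving the 3-allyl-1,4-dioxan-2-one F4 (either C11 epimer is usable).
- LiN(SiMe3)2 (THF, −78 to 0 °C) generates the lactone enolate, which adds to the nitrile carbon in a Thorpe–Ziegler-type cyclisation. This forms C10–C11, can only occur on the face that carries the tether, and gives the imine F5.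
- Mild aqueous acid hydrolyses F5 to ketone 17.

Step 14. The facial selectivity may be poor or inverted, because the cage has a bias of its own that may oppose the catalyst. The C8–C9 part of the carbon bridge can fold toward the lactone bridge, and chain B on C6 leans over the face next to the ether bridge. The fallback sets out from 22 and returns at 23. It replaces kinetic hydride delivery by thermodynamic control.
- NaBH4/CeCl3 (MeOH, −40 °C) reduces 22 under substrate control, presumably to the C10-epimeric alcohol F6.
- F6 is then equilibrated by reversible hydrogen transfer with catalytic [(η5-Ph4C4CO)2H]Ru2(CO)4(μ-H) in toluene at 80 °C.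
- The equilibrium should favour 23, whose hydroxyl points to the open lactone side of the cage and can hydrogen-bond to the lactone carbonyl.

Step 7. The Lewis acid may rearrange the 2,2-disubstituted epoxide to an aldehyde, or the thermally labile dienolate may decay before it alkylates. The fallback sets out from 9 and returns at 14. It uses a more nucleophilic acetoacetate dianion without Lewis acid.
- The dianion of tert-butyl acetoacetate (NaH, then n-BuLi, THF, 0 °C to rt) opens 9 at C8 to give the tert-butyl hydroxy keto ester F7, which is in equilibrium with its cyclic hemiketal.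
- Heating F7 in dilute refluxing toluene expels tert-butanol and gives the same acylketene 13, which lactonises to 14.

Further compounds
F1 | step 10 | (4R,5S,8Z)-10-[(tert-butyldimethylsilyl)oxy]-4-hydroxy-4,8-dimethyl-5-(prop-2-en-1-yloxy)dec-8-enenitrile | C=CCO[C@@H](CC/C(C)=C\CO[Si](C)(C)C(C)(C)C)[C@](C)(O)CCC#N
F2 | step 10 | (3R,4S,7Z)-9-[(tert-butyldimethylsilyl)oxy]-1-cyano-3,7-dimethyl-4-(prop-2-en-1-yloxy)non-7-en-3-yl bromoacetate | C=CCO[C@@H](CC/C(C)=C\CO[Si](C)(C)C(C)(C)C)[C@](C)(OC(=O)CBr)CCC#N
F3 | step 10 | (3R,4S,7Z)-9-[(tert-butyldimethylsilyl)oxy]-1-cyano-3,7-dimethyl-4-(prop-2-en-1-yloxy)non-7-en-3-yl diazoacetate | C=CCO[C@@H](CC/C(C)=C\CO[Si](C)(C)C(C)(C)C)[C@](C)(OC(=O)C=[N+]=[N-])CCC#N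
F4 | step 10 | 3-[(2R,3S)-3-{(3Z)-5-[(tert-butyldimethylsilyl)oxy]-3-methylpent-3-en-1-yl}-2-methyl-6-oxo-5-(prop-2-en-1-yl)-1,4-dioxan-2-yl]propanenitrile | C=CCC1O[C@@H](CC/C(C)=C\CO[Si](C)(C)C(C)(C)C)[C@@](C)(CCC#N)OC1=O
F5 | step 10 | (1R,5R,9S)-9-{(3Z)-5-[(tert-butyldimethylsilyl)oxy]-3-methylpent-3-en-1-yl}-2-imino-5-methyl-1-(prop-2-en-1-yl)-6,8-dioxabicyclo[3.2.2]nonan-7-one | C=CC[C@@]12O[C@@H](CC/C(C)=C\CO[Si](C)(C)C(C)(C)C)[C@@](C)(CCC1=N)OC2=O
F6 | step 14 | ethyl (2Z)-5-[(1R,2R,5R,9S)-9-{(3Z)-5-[(tert-butyldimethylsilyl)oxy]-3-methylpent-3-en-1-yl}-2-hydroxy-5-methyl-7-oxo-6,8-dioxabicyclo[3.2.2]nonan-1-yl]-2-methylpent-2-enoate | CCOC(=O)/C(C)=C\CC[C@@]12O[C@@H](CC/C(C)=C\CO[Si](C)(C)C(C)(C)C)[C@@](C)(CC[C@H]1O)OC2=O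
F7 | step 7 | tert-butyl (6R,7S,10Z)-12-[(tert-butyldimethylsilyl)oxy]-6-hydroxy-6,10-dimethyl-3-oxo-7-(prop-2-en-1-yloxy)dodec-10-enoate | C=CCO[C@@H](CC/C(C)=C\CO[Si](C)(C)C(C)(C)C)[C@](C)(O)CCC(=O)CC(=O)OC(C)(C)C
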